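The amounts charged and the readings so far stand here.

| flask | free monomer | transfer agent | initiator | remark | time |
|---|---|---|---|---|---|
| Friday's | 1 M | 0.15 M | 5 mM | run made earlier |  |
| Sunday's | 1 M | 0.60 M | 5 mM | run made earlier |  |
| Thursday's | 1 M | 0.30 M | 7.5 mM | run made earlier |  |
| spring | 1.0 M | 0.300 M | 5.0 mM |  | 10 min |
| dusk | 1.0 M | 0.300 M | 5.0 mM |  | 3.0 min |

| run | time / min | monomer in chains / % | free monomer / % |
|---|---|---|---|
| Friday's | 0.500 | 2.5 | 98.0 |
| Friday's | 1.50 | 17.8 | 81.7 |
| Friday's | 3.00 | 47.9 | 51.7 |
| Friday's | 4.00 | 64.0 | 35.7 |
| Friday's | 6.00 | 83.7 | 16.0 |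
| Friday's | 8.00 | 92.8 | 7.0 |
| Friday's | 10.0 | 97.3 | 3.1 |
| Sunday's | 1.33 | 14.2 | 84.6 |
| Sunday's | 3.00 | 46.3 | 54.1 |
| Sunday's | 4.00 | 61.3 | 38.5 |
| Sunday's | 6.00 | 80.7 | 19.6 |
| Sunday's | 8.00 | 89.7 | 10.2 |
| Sunday's | 10.0 | 93.7 | 5.8 |
| Thursday's | 0.833 | 9.7 | 90.2 |
| Thursday's | 1.50 | 25.7 | 75.4 |
| Thursday's | 3.00 | 60.5 | 39.0 |
| Thursday's | 5.00 | 85.6 | 14.9 |
| Thursday's | 10.0 | 98.9 | 1.4 |

(readings scatter by 0.3 percentage points)

- the average divides the monomer in chains by the number of chains begun, living and dead together
- the numbers in the tables scatter with a standard deviation of 0.3 percentage points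
- on the list of suspects stand: free monomer + initiator -> living end + monomer in chains; free monomer + living end -> monomer in chains + living end; living end + transfer agent -> dead chain
- the earlier runs do not show the number of chains; that part of a forecast is a guess

- which of the two ends with the longer chains by the average number of monomer units in a chain (chains begun, living or dead) ("neither" if they lie within 10%) (spring / dusk / neither)
- average number of monomer units in a chain (chains begun, living or dead) at the end, spring
- average number of monomer units in a chain (chains begun, living or dead) at the end, dusk

The length asked is monomer in chains over chains begun, and the readings never count chains. Free monomer, M, does fall in a pseudo-first-order way, though, with a slope s = −d ln M/dt that this reckoning takes as proportional to the living ends, so s can serve as a count of them.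

Friday's and Sunday's runs share one initiator charge, which gives two ways to the same late count. Bare, they part: s is 0.407 min⁻¹ on Friday's run and 0.282 min⁻¹ on Sunday's. Sunday's slope also sags at 0.0729 min⁻¹, read here as living ends dying on the transfer agent. A dead chain is still a chain begun, so the count restored adds that sag, scaled to each run's transfer agent, times ln(charged M/M). The counts become 0.463 min⁻¹ and 0.469 min⁻¹, which agree, so the bare slope is the one that misleads.

Sunday's early window gives a restored count of 0.296 min⁻¹. Call exposure, Y, the area under free monomer against time. Y is 108 M·s for that window and 228 M·s for the last, about twice. If initiator left is exp(−aY), doubling Y multiplies the count by 1 + exp(−aY). That gives a = 0.282 M⁻¹ min⁻¹, the initiator's loss per unit of exposure.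

Spring and dusk lie between those runs in transfer agent, so interpolation gives exposures of 225 M·s for spring and 143 M·s for dusk. Chains begun are then 3.26 mM for spring and 2.45 mM for dusk. Monomer in chains, taken as the free monomer lost, is 0.960 M for spring and 0.475 M for dusk. This reckoning's lengths are 294 for spring and 194 for dusk.

The forecast says spring, with 228 and 136, and holds that “the transfer agent barely matters to rate”. The lengths reckoned here are longer than the forecast's for spring and for dusk.

The flask gives spring, with 287 for spring and 185 for dusk.

    free monomer + initiator → living end + monomer in chains (k = 0.297 M⁻¹ min⁻¹)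
    free monomer + living end → monomer in chains + living end, rate k2*[living end]*[free monomer] (k = 142 M⁻¹ min⁻¹)
    living end + transfer agent → dead chain (kL = 0.125 M⁻¹ min⁻¹)

Spring keeps 33% of its initiator at 10.0 min, where exp(−aY) gave 34.7%. The neighbour of spring charged with 0.25 M of free monomer, other charges and time held, keeps 22.5% of it. A straight line gives it an exposure of 91.9 M·s, so 64.9% of initiator left, 1.76 mM of chains begun and a length of 110. The neighbour itself has 63% of its initiator left and a length of 106.

(The readings stem from a simulated flask for substances that don't exist; the scatter is artificial.)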